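**Strategy.** Ring C is a 1,2,3,5-tetraoxygenated benzene whose para carbons C1 and C4 carry the ether oxygens to ring B and ring D. It is not pre-formed but assembled last. A thermal cyclobutenone–ynol ether benzannulation joins a 4-aryloxy-3-ethoxycyclobutenone (rings A, B, G; four ring C carbons with O1, O2, O6) to an aryl ethynyl ether (rings D, E, F, E′, F′; C3 and C4 with O4). It forms C2–C3, C4–C5 and C1–C2 and delivers both crowded diaryl ethers ready-made. Each half is built from benzaldehydes by bromination/Suzuki coupling, etherification and Dakin oxidation, the formyl carbon marking each future phenol oxygen. One BBr3 treatment then frees all hydroxyls.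

Key step: step 15

**Remarks on the chemistry (assumptions)**
- Ring labels: A = terminal 3,5-dioxygenated phenoxy ring; B = ring carrying O–A at B1, O–C at B4 and aryl ring G at B5; C = central ring (C1–O–B, C2/C6 hydroxyls, C4–O–D); D = ring with D1–O–C, D4 oxygen, and two identical biaryl arms E–F and E′–F′ on O2 and O6; F, F′, G = 2,4,6-trioxygenated phenyl rings.
- The two precursors and the product of step 15 were re-derived atom by atom from the target. The regiochemistry (ketone carbon → C2–OH, enol ether carbon → C6–OEt, sp3 carbon → C1, alkyne carbons → C3/C4) maps correctly, so no structural correction is needed.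
- Precursor design choices: the enol ether is ethyl (ethoxyacetylene is commercial, and the group falls with the methyl ethers). The ynol ether is aryl and terminal, so it cannot lose an alkene by retro-ene fragmentation on heating and leaves no extra group on C3. All spectator hydroxyls are methyl ethers.
- The target has no stereogenic element (each biaryl axis carries a symmetric ring). Cyclobutenone 15 is used as the racemate.
- Compounds 1, 3, 6, 10, 12, 16, 21 and 26 are assumed to be purchased.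

**Route**

Step 1
Reactants: 1 4-(benzyloxy)-3,5-dimethoxybenzaldehyde
Product: 2 4-(benzyloxy)-2-bromo-3,5-dimethoxybenzaldehyde
Conditions: NBS, DMF, 0 °C → rt
Reagents that add atoms: N-bromosuccinimide, O=C1CCC(=O)N1Br
Why: Electrophilic aromatic bromination; the only free positions (C2/C6, equivalent) are ortho and para to the two methoxy groups, and the formyl and bromo groups slow a second substitution.

Step 2
Reactants: 2 4-(benzyloxy)-2-bromo-3,5-dimethoxybenzaldehyde; 3 2,4,6-trimethoxyphenylboronic acid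
Product: 4 4-(benzyloxy)-3,5-dimethoxy-2-(2,4,6-trimethoxyphenyl)benzaldehyde
Conditions: Pd(OAc)2, SPhos, K3PO4, PhMe/H2O, 100 °C
Reagents that add atoms: none
Why: Suzuki–Miyaura coupling with a bulky dialkylbiarylphosphine, the established answer to tetra-ortho-substituted biaryls and to protodeboronation of 2,6-dimethoxyarylboronic acids; the ortho formyl group assists oxidative addition.

Step 3
Reactants: 4 4-(benzyloxy)-3,5-dimethoxy-2-(2,4,6-trimethoxyphenyl)benzaldehyde
Product: 5 4-hydroxy-3,5-dimethoxy-2-(2,4,6-trimethoxyphenyl)benzaldehyde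
Conditions: H2 (1 atm), Pd/C, EtOAc, rt
Reagents that add atoms: none
Why: Catalytic hydrogenolysis of the benzyl aryl ether, which should outpace reduction of the hindered, electron-rich aryl aldehyde in an aprotic solvent if stopped after one equivalent of hydrogen.

Step 4
Reactants: 5 4-hydroxy-3,5-dimethoxy-2-(2,4,6-trimethoxyphenyl)benzaldehyde; 6 1-iodo-3,5-dimethoxybenzene
Product: 7 4-(3,5-dimethoxyphenoxy)-3,5-dimethoxy-2-(2,4,6-trimethoxyphenyl)benzaldehyde
Conditions: CuI, picolinic acid, K3PO4, DMSO, 90 °C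
Reagents that add atoms: none
Why: Ullmann-type copper-catalysed O-arylation under conditions suited to 2,6-disubstituted phenols; ring A enters only after the bromination, so its three activated positions never meet an electrophile.

Step 5
Reactants: 7 4-(3,5-dimethoxyphenoxy)-3,5-dimethoxy-2-(2,4,6-trimethoxyphenyl)benzaldehyde
Product: 9 4-(3,5-dimethoxyphenoxy)-3,5-dimethoxy-2-(2,4,6-trimethoxyphenyl)phenol, via aryl formate 8 (not isolated)
Conditions: mCPBA, CH2Cl2, 0 °C → rt; Na2SO3 wash; then K2CO3, MeOH, rt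
Reagents that add atoms: 3-chloroperoxybenzoic acid, OOC(=O)c1cccc(Cl)c1
Why: Dakin-type Baeyer–Villiger oxidation; the aryl group with its para aryloxy donor migrates in preference to hydride, and methanolysis of the formate unveils O4 of ring B where the formyl carbon stood.

Step 6
Reactants: 9 4-(3,5-dimethoxyphenoxy)-3,5-dimethoxy-2-(2,4,6-trimethoxyphenyl)phenol; 10 bromoacetic acid
Product: 11 2-[4-(3,5-dimethoxyphenoxy)-3,5-dimethoxy-2-(2,4,6-trimethoxyphenyl)phenoxy]acetic acid
Conditions: NaH, THF, 0 °C → reflux; then aq. HCl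
Reagents that add atoms: none
Why: Williamson ether synthesis of the phenoxide with sodium bromoacetate, giving the aryloxyacetic acid directly.

Step 7
Reactants: 11 2-[4-(3,5-dimethoxyphenoxy)-3,5-dimethoxy-2-(2,4,6-trimethoxyphenyl)phenoxy]acetic acid; 12 ethoxyacetylene
Product: 15 4-[4-(3,5-dimethoxyphenoxy)-3,5-dimethoxy-2-(2,4,6-trimethoxyphenyl)phenoxy]-3-ethoxycyclobut-2-en-1-one (racemic), via acid chloride 13 (not isolated), via aryloxyketene 14 (not isolated)
Conditions: 1-chloro-N,N,2-trimethylprop-1-en-1-amine, CH2Cl2, 0 °C → rt; then 12 (excess), Et3N (slow addition), Et2O, 0 °C → rt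
Reagents that add atoms: none
Why: The acid chloride is made under neutral conditions (no HCl or Vilsmeier-type electrophile to attack rings A and G), dehydrochlorinated to the aryloxyketene and trapped by ketene–ynol ether [2+2] cycloaddition, the nucleophilic CH carbon of ethoxyacetylene bonding to the ketene carbonyl carbon to give the 3-ethoxy-4-aryloxy isomer; the new C4 stereocentre forms as a racemate, which is harmless because it becomes aromatic C1 of ring C.

Step 8
Reactants: 16 2,4,6-trimethoxybenzaldehyde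
Product: 17 3-bromo-2,4,6-trimethoxybenzaldehyde
Conditions: NBS, CH2Cl2, 0 °C
Reagents that add atoms: N-bromosuccinimide, O=C1CCC(=O)N1Br
Why: Electrophilic aromatic bromination at one of the two equivalent positions between methoxy groups; one equivalent of NBS in the cold should stop at the monobromide because bromine deactivates the ring.

Step 9
Reactants: 17 3-bromo-2,4,6-trimethoxybenzaldehyde; 3 2,4,6-trimethoxyphenylboronic acid
Product: 18 2,2',4,4',6,6'-hexamethoxybiphenyl-3-carbaldehyde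
Conditions: Pd(OAc)2, SPhos, K3PO4, PhMe/H2O, 100 °C
Reagents that add atoms: none
Why: Suzuki–Miyaura coupling as in step 2, here giving a tetra-ortho-methoxy biaryl; excess boronic acid covers losses to protodeboronation.

Step 10
Reactants: 18 2,2',4,4',6,6'-hexamethoxybiphenyl-3-carbaldehyde
Product: 20 2,2',4,4',6,6'-hexamethoxybiphenyl-3-ol, via aryl formate 19 (not isolated)
Conditions: mCPBA, CH2Cl2, 0 °C → rt; Na2SO3 wash; then K2CO3, MeOH, rt
Reagents that add atoms: 3-chloroperoxybenzoic acid, OOC(=O)c1cccc(Cl)c1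
Why: Dakin-type Baeyer–Villiger oxidation; the 2,4,6-trioxygenated aryl group migrates readily, and methanolysis leaves the ring E hydroxyl flanked by two methoxy groups.

Step 11
Reactants: 20 2,2',4,4',6,6'-hexamethoxybiphenyl-3-ol (2.2 equiv); 21 2,6-difluoro-4-methoxybenzaldehyde
Product: 23 2,6-bis[(2,2',4,4',6,6'-hexamethoxybiphenyl-3-yl)oxy]-4-methoxybenzaldehyde, via monoaryl ether 22 (not isolated)
Conditions: Cs2CO3, DMSO, 110 °C
Reagents that add atoms: none
Why: Two successive nucleophilic aromatic substitutions (addition–elimination) of fluoride ortho to the formyl group; fluoride is small enough for the crowded phenoxide, and the activating aldehyde later becomes O1 of ring D.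

Step 12
Reactants: 23 2,6-bis[(2,2',4,4',6,6'-hexamethoxybiphenyl-3-yl)oxy]-4-methoxybenzaldehyde
Product: 25 2,6-bis[(2,2',4,4',6,6'-hexamethoxybiphenyl-3-yl)oxy]-4-methoxyphenol, via aryl formate 24 (not isolated)
Conditions: mCPBA, CH2Cl2, 0 °C → rt; Na2SO3 wash; then K2CO3, MeOH (degassed), rt
Reagents that add atoms: 3-chloroperoxybenzoic acid, OOC(=O)c1cccc(Cl)c1
Why: Dakin-type Baeyer–Villiger oxidation; the migrating aryl group bears two ortho aryloxy donors and a para methoxy donor, and the peracid is destroyed before the electron-rich phenol is unveiled.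

Step 13
Reactants: 25 2,6-bis[(2,2',4,4',6,6'-hexamethoxybiphenyl-3-yl)oxy]-4-methoxyphenol; 26 trichloroethylene
Product: 28 (E)-1,2-dichlorovinyl ether of phenol 25, via dichloroacetylene 27 (not isolated)
Conditions: K2CO3, DMF, 70 °C
Reagents that add atoms: none
Why: Base-induced dehydrochlorination of trichloroethylene gives dichloroacetylene, to which the phenoxide adds in anti fashion, a known route to (E)-1,2-dichlorovinyl aryl ethers; the slim linear electrophile can reach the crowded D1 oxygen.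

Step 14
Reactants: 28 (E)-1,2-dichlorovinyl ether of phenol 25
Product: 31 ethynyl ether of phenol 25, via chloroethynyl ether 29 (not isolated), via lithium aryloxyacetylide 30 (not isolated)
Conditions: n-BuLi (2.2 equiv), THF, −78 → −40 °C; then MeOH, −78 °C
Reagents that add atoms: none
Why: Dehydrochlorination by n-BuLi gives the chloroalkynyl ether and chlorine–lithium exchange gives the lithium acetylide, which is protonated cold (elimination/exchange route to ynol ethers); at −78 °C this is much faster than ortho-lithiation of the methoxyarenes.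

Step 15
Reactants: 15 4-aryloxy-3-ethoxycyclobut-2-en-1-one (rings A, B, G); 31 ethynyl ether of phenol 25 (rings D, E, F, E′, F′; 1.2 equiv)
Product: 36 3-ethoxy-2-[aryloxy of phenol 9]-5-[aryloxy of phenol 25]phenol (protected nonamer), via vinylketene 32 (not isolated), via vinylcyclobutenone 33 (not isolated), via dienylketene 34 (not isolated), via cyclohexadienone 35 (not isolated)
Conditions: PhMe, 80 → 110 °C, sealed tube, Ar
Reagents that add atoms: none
Why: Proposed new method: heating should open cyclobutenone 15 by 4π conrotation (aryloxy group rotating outward) to vinylketene 32, whose ketene C=C adds ynol ether 31 in a [2+2] cycloaddition to give 33; a second 4π opening gives dienylketene 34, which closes ring C by thermal 6π disrotatory electrocyclization (C1–C2 bond) to dienone 35, and enolization aromatizes it. The closest known reaction is the Danheiser benzannulation of cyclobutenones with alkoxy- and siloxyalkynes; new here are the 4-aryloxy-3-alkoxy substitution of the cyclobutenone and an aryl ethynyl ether as ketenophile. Ring C is closed by a pericyclic step and not by substitution on a crowded arene, so the hindered C1–O and C4–O ethers arrive intact. No stereocentre survives: C4 of 15 and the sp3 centres of 33 and 35 all become aromatic carbons. The step needs regioselectivity in the [2+2] event, secured by the polarization of the ynol ether, whose unsubstituted nucleophilic carbon bonds to the electrophilic ketene carbon so that O4 ends para to O1; the neutral, reagent-free conditions spare the twenty methyl ethers.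

Step 16
Reactants: 36 protected nonamer
Product: 37 target nonamer (CNP0117322.0)
Conditions: BBr3 (large excess), CH2Cl2, −78 °C → rt; then H2O, 0 °C; isolation under Ar
Reagents that add atoms: none
Why: Lewis acid-mediated ether cleavage: bromide attacks the methyl and ethyl groups of the boron-complexed ethers while diaryl ether and biaryl bonds are inert, so all twenty-one alkyl ethers should fall in one operation; no stereocentre is involved.

**Compound list**

1 | 4-(benzyloxy)-3,5-dimethoxybenzaldehyde | O=Cc1cc(OC)c(OCc2ccccc2)c(OC)c1 | starting material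
2 | 4-(benzyloxy)-2-bromo-3,5-dimethoxybenzaldehyde | O=Cc1cc(OC)c(OCc2ccccc2)c(OC)c1Br | intermediate
3 | 2,4,6-trimethoxyphenylboronic acid | COc1cc(OC)c(B(O)O)c(OC)c1 | starting material
4 | 4-(benzyloxy)-3,5-dimethoxy-2-(2,4,6-trimethoxyphenyl)benzaldehyde | O=Cc1cc(OC)c(OCc2ccccc2)c(OC)c1-c1c(OC)cc(OC)cc1OC | intermediate
5 | 4-hydroxy-3,5-dimethoxy-2-(2,4,6-trimethoxyphenyl)benzaldehyde | O=Cc1cc(OC)c(O)c(OC)c1-c1c(OC)cc(OC)cc1OC | intermediate
6 | 1-iodo-3,5-dimethoxybenzene | COc1cc(I)cc(OC)c1 | starting material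
7 | 4-(3,5-dimethoxyphenoxy)-3,5-dimethoxy-2-(2,4,6-trimethoxyphenyl)benzaldehyde | O=Cc1cc(OC)c(Oc2cc(OC)cc(OC)c2)c(OC)c1-c1c(OC)cc(OC)cc1OC | intermediate
8 | 4-(3,5-dimethoxyphenoxy)-3,5-dimethoxy-2-(2,4,6-trimethoxyphenyl)phenyl formate (not isolated) | O=COc1cc(OC)c(Oc2cc(OC)cc(OC)c2)c(OC)c1-c1c(OC)cc(OC)cc1OC | intermediate
9 | 4-(3,5-dimethoxyphenoxy)-3,5-dimethoxy-2-(2,4,6-trimethoxyphenyl)phenol (ring A–B–G phenol) | Oc1cc(OC)c(Oc2cc(OC)cc(OC)c2)c(OC)c1-c1c(OC)cc(OC)cc1OC | intermediate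
10 | bromoacetic acid | OC(=O)CBr | starting material
11 | 2-[4-(3,5-dimethoxyphenoxy)-3,5-dimethoxy-2-(2,4,6-trimethoxyphenyl)phenoxy]acetic acid | OC(=O)COc1cc(OC)c(Oc2cc(OC)cc(OC)c2)c(OC)c1-c1c(OC)cc(OC)cc1OC | intermediate
12 | ethoxyacetylene | CCOC#C | starting material
13 | acid chloride of 11 (not isolated) | ClC(=O)COc1cc(OC)c(Oc2cc(OC)cc(OC)c2)c(OC)c1-c1c(OC)cc(OC)cc1OC | intermediate
14 | aryloxyketene from 13 (not isolated) | O=C=COc1cc(OC)c(Oc2cc(OC)cc(OC)c2)c(OC)c1-c1c(OC)cc(OC)cc1OC | intermediate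
15 | 4-[4-(3,5-dimethoxyphenoxy)-3,5-dimethoxy-2-(2,4,6-trimethoxyphenyl)phenoxy]-3-ethoxycyclobut-2-en-1-one (racemic) | CCOC1=CC(=O)C1Oc1cc(OC)c(Oc2cc(OC)cc(OC)c2)c(OC)c1-c1c(OC)cc(OC)cc1OC | intermediate
16 | 2,4,6-trimethoxybenzaldehyde | COc1cc(OC)c(C=O)c(OC)c1 | starting material
17 | 3-bromo-2,4,6-trimethoxybenzaldehyde | COc1cc(OC)c(C=O)c(OC)c1Br | intermediate
18 | 2,2',4,4',6,6'-hexamethoxybiphenyl-3-carbaldehyde | COc1cc(OC)c(C=O)c(OC)c1-c1c(OC)cc(OC)cc1OC | intermediate
19 | 2,2',4,4',6,6'-hexamethoxybiphenyl-3-yl formate (not isolated) | COc1cc(OC)c(OC=O)c(OC)c1-c1c(OC)cc(OC)cc1OC | intermediate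
20 | 2,2',4,4',6,6'-hexamethoxybiphenyl-3-ol (ring E–F phenol) | COc1cc(OC)c(O)c(OC)c1-c1c(OC)cc(OC)cc1OC | intermediate
21 | 2,6-difluoro-4-methoxybenzaldehyde | COc1cc(F)c(C=O)c(F)c1 | starting material
22 | 2-fluoro-6-[(2,2',4,4',6,6'-hexamethoxybiphenyl-3-yl)oxy]-4-methoxybenzaldehyde (not isolated) | COc1cc(F)c(C=O)c(Oc2c(OC)cc(OC)c(-c3c(OC)cc(OC)cc3OC)c2OC)c1 | intermediate
23 | 2,6-bis[(2,2',4,4',6,6'-hexamethoxybiphenyl-3-yl)oxy]-4-methoxybenzaldehyde | O=Cc1c(Oc2c(OC)cc(OC)c(-c3c(OC)cc(OC)cc3OC)c2OC)cc(OC)cc1Oc1c(OC)cc(OC)c(-c2c(OC)cc(OC)cc2OC)c1OC | intermediate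
24 | 2,6-bis[(2,2',4,4',6,6'-hexamethoxybiphenyl-3-yl)oxy]-4-methoxyphenyl formate (not isolated) | O=COc1c(Oc2c(OC)cc(OC)c(-c3c(OC)cc(OC)cc3OC)c2OC)cc(OC)cc1Oc1c(OC)cc(OC)c(-c2c(OC)cc(OC)cc2OC)c1OC | intermediate
25 | 2,6-bis[(2,2',4,4',6,6'-hexamethoxybiphenyl-3-yl)oxy]-4-methoxyphenol (ring D pentamer phenol) | Oc1c(Oc2c(OC)cc(OC)c(-c3c(OC)cc(OC)cc3OC)c2OC)cc(OC)cc1Oc1c(OC)cc(OC)c(-c2c(OC)cc(OC)cc2OC)c1OC | intermediate
26 | trichloroethylene | ClC=C(Cl)Cl | starting material
27 | dichloroacetylene (not isolated) | ClC#CCl | intermediate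
28 | (E)-1,2-dichlorovinyl ether of phenol 25 | Cl/C=C(/Cl)Oc1c(Oc2c(OC)cc(OC)c(-c3c(OC)cc(OC)cc3OC)c2OC)cc(OC)cc1Oc1c(OC)cc(OC)c(-c2c(OC)cc(OC)cc2OC)c1OC | intermediate
29 | chloroethynyl ether of phenol 25 (not isolated) | ClC#COc1c(Oc2c(OC)cc(OC)c(-c3c(OC)cc(OC)cc3OC)c2OC)cc(OC)cc1Oc1c(OC)cc(OC)c(-c2c(OC)cc(OC)cc2OC)c1OC | intermediate
30 | lithium aryloxyacetylide of phenol 25 (not isolated) | [Li]C#COc1c(Oc2c(OC)cc(OC)c(-c3c(OC)cc(OC)cc3OC)c2OC)cc(OC)cc1Oc1c(OC)cc(OC)c(-c2c(OC)cc(OC)cc2OC)c1OC | intermediate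
31 | ethynyl ether of phenol 25 | C#COc1c(Oc2c(OC)cc(OC)c(-c3c(OC)cc(OC)cc3OC)c2OC)cc(OC)cc1Oc1c(OC)cc(OC)c(-c2c(OC)cc(OC)cc2OC)c1OC | intermediate
32 | 4-aryloxy-3-ethoxybuta-1,3-dien-1-one, vinylketene from 15, aryloxy group outward (not isolated) | O=C=C/C(OCC)=C/Oc1cc(OC)c(Oc2cc(OC)cc(OC)c2)c(OC)c1-c1c(OC)cc(OC)cc1OC | intermediate
33 | 3-(ring D aryloxy)-4-[2-(ring B aryloxy)-1-ethoxyvinyl]cyclobut-2-en-1-one, racemic (not isolated) | O=C1C=C(Oc2c(Oc3c(OC)cc(OC)c(-c4c(OC)cc(OC)cc4OC)c3OC)cc(OC)cc2Oc2c(OC)cc(OC)c(-c3c(OC)cc(OC)cc3OC)c2OC)C1/C(OCC)=C/Oc1cc(OC)c(Oc2cc(OC)cc(OC)c2)c(OC)c1-c1c(OC)cc(OC)cc1OC | intermediate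
34 | 3-(ring D aryloxy)-5-ethoxy-6-(ring B aryloxy)hexa-1,3,5-trien-1-one, dienylketene with cis central double bond (not isolated) | O=C=C/C(Oc1c(Oc2c(OC)cc(OC)c(-c3c(OC)cc(OC)cc3OC)c2OC)cc(OC)cc1Oc1c(OC)cc(OC)c(-c2c(OC)cc(OC)cc2OC)c1OC)=C\C(OCC)=C\Oc1cc(OC)c(Oc2cc(OC)cc(OC)c2)c(OC)c1-c1c(OC)cc(OC)cc1OC | intermediate
35 | 6-(ring B aryloxy)-5-ethoxy-3-(ring D aryloxy)cyclohexa-2,4-dien-1-one, racemic (not isolated) | O=C1C=C(Oc2c(Oc3c(OC)cc(OC)c(-c4c(OC)cc(OC)cc4OC)c3OC)cc(OC)cc2Oc2c(OC)cc(OC)c(-c3c(OC)cc(OC)cc3OC)c2OC)C=C(OCC)C1Oc1cc(OC)c(Oc2cc(OC)cc(OC)c2)c(OC)c1-c1c(OC)cc(OC)cc1OC | intermediate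
36 | protected nonamer: ring C with free C2 hydroxyl and C6 ethyl ether, twenty methyl ethers elsewhere | COc1cc(OC)cc(Oc2c(OC)cc(Oc3c(O)cc(Oc4c(Oc5c(OC)cc(OC)c(-c6c(OC)cc(OC)cc6OC)c5OC)cc(OC)cc4Oc4c(OC)cc(OC)c(-c5c(OC)cc(OC)cc5OC)c4OC)cc3OCC)c(-c3c(OC)cc(OC)cc3OC)c2OC)c1 | intermediate
37 | target nonamer CNP0117322.0 (twenty-two free hydroxyls) | Oc1cc(O)cc(Oc2c(O)cc(Oc3c(O)cc(Oc4c(Oc5c(O)cc(O)c(-c6c(O)cc(O)cc6O)c5O)cc(O)cc4Oc4c(O)cc(O)c(-c5c(O)cc(O)cc5O)c4O)cc3O)c(-c3c(O)cc(O)cc3O)c2O)c1 | target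

**Step count and risk**

Total: 16 steps. Longest linear sequence: 9 steps (steps 1–7 or 8–14, then 15 and 16).

Steps most likely to fail:

1. Step 15 (the proposed new method). The vinylketene may dimerize, or acylate the product phenol, faster than it is captured by a bulky and only moderately nucleophilic aryl ynol ether, and the ynol ether may decompose at the temperature needed for ring opening. Fallback by known ether chemistry, setting out from phenols 9 and 25: Ullmann coupling of 9 with 4-bromo-3,5-dimethoxybenzaldehyde (CuI, picolinic acid, K3PO4, DMSO) should give the diaryl ether aldehyde F1. Dakin oxidation (mCPBA, then K2CO3/MeOH) via aryl formate F2 gives the ring C phenol F3 with its hydroxyl at C4. Triflation (Tf2O, pyridine) gives aryl triflate F4. Palladium-catalysed C–O coupling of F4 with the hindered phenol 25 (Pd(OAc)2, 2-di-tert-butylphosphino-2',4',6'-triisopropylbiphenyl, K3PO4, PhMe, 100 °C) gives the permethylated nonamer F5. Exhaustive demethylation of F5 with BBr3 rejoins the route at 37.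

2. Step 13. Addition of the very crowded D1 phenoxide to transient dichloroacetylene may be outrun by decomposition of that electrophile, leaving the phenol unconverted. Fallback, setting out from aldehyde 23: the Baeyer–Villiger oxidation is stopped at the aryl formate 24, which is isolated. Ramirez-type dibromomethylenation of the formate carbonyl (CBr4, PPh3, CH2Cl2) gives the 2,2-dibromovinyl ether F6. Treatment with n-BuLi (−78 °C), then methanol, gives the lithium acetylide 30 and from it the ethynyl ether, rejoining the route at 31.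

3. Step 16. Partly cleaved aryloxyboron species may precipitate and stall the cleavage, and the free polyphenol may oxidize during isolation. Fallback, setting out from 36: after BBr3 treatment and aqueous quench the crude polyphenol is acetylated at once (Ac2O, pyridine) to the docosaacetate F7, which can be chromatographed and separated from under-cleaved material. Acid methanolysis of F7 (HCl in degassed MeOH, rt) then releases the target, rejoining the route at 37.

**Further compounds**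

F1 | step 15 | 4-[4-(3,5-dimethoxyphenoxy)-3,5-dimethoxy-2-(2,4,6-trimethoxyphenyl)phenoxy]-3,5-dimethoxybenzaldehyde | O=Cc1cc(OC)c(Oc2cc(OC)c(Oc3cc(OC)cc(OC)c3)c(OC)c2-c2c(OC)cc(OC)cc2OC)c(OC)c1
F2 | step 15 | aryl formate from F1 | O=COc1cc(OC)c(Oc2cc(OC)c(Oc3cc(OC)cc(OC)c3)c(OC)c2-c2c(OC)cc(OC)cc2OC)c(OC)c1
F3 | step 15 | 4-[4-(3,5-dimethoxyphenoxy)-3,5-dimethoxy-2-(2,4,6-trimethoxyphenyl)phenoxy]-3,5-dimethoxyphenol | Oc1cc(OC)c(Oc2cc(OC)c(Oc3cc(OC)cc(OC)c3)c(OC)c2-c2c(OC)cc(OC)cc2OC)c(OC)c1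
F4 | step 15 | trifluoromethanesulfonate of F3 | O=S(=O)(Oc1cc(OC)c(Oc2cc(OC)c(Oc3cc(OC)cc(OC)c3)c(OC)c2-c2c(OC)cc(OC)cc2OC)c(OC)c1)C(F)(F)F
F5 | step 15 | permethylated nonamer (ring C as 2,6-dimethyl ether, twenty-two methyl ethers in all) | COc1cc(Oc2c(Oc3c(OC)cc(OC)c(-c4c(OC)cc(OC)cc4OC)c3OC)cc(OC)cc2Oc2c(OC)cc(OC)c(-c3c(OC)cc(OC)cc3OC)c2OC)cc(OC)c1Oc1cc(OC)c(Oc2cc(OC)cc(OC)c2)c(OC)c1-c1c(OC)cc(OC)cc1OC
F6 | step 13 | 2,2-dibromovinyl ether of phenol 25 | BrC(Br)=COc1c(Oc2c(OC)cc(OC)c(-c3c(OC)cc(OC)cc3OC)c2OC)cc(OC)cc1Oc1c(OC)cc(OC)c(-c2c(OC)cc(OC)cc2OC)c1OC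
F7 | step 16 | docosaacetate of the target | CC(=O)Oc1cc(OC(C)=O)cc(Oc2c(OC(C)=O)cc(Oc3c(OC(C)=O)cc(Oc4c(Oc5c(OC(C)=O)cc(OC(C)=O)c(-c6c(OC(C)=O)cc(OC(C)=O)cc6OC(C)=O)c5OC(C)=O)cc(OC(C)=O)cc4Oc4c(OC(C)=O)cc(OC(C)=O)c(-c5c(OC(C)=O)cc(OC(C)=O)cc5OC(C)=O)c4OC(C)=O)cc3OC(C)=O)c(-c3c(OC(C)=O)cc(OC(C)=O)cc3OC(C)=O)c2OC(C)=O)c1
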